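A small charge of substrate, such as the 0.50 M in grey, gives first product only as far as it turns over, so we count how far it gets before reckoning any yield.

| setting | east | south | grey | green |
|---|---|---|---|---|
| substrate | 0.80 M | 0.46 M | 0.50 M | 0.80 M |
| coupling partner | 2.4 M | 1.6 M | 2.50 M | 1.60 M |
| temperature | 32 °C | 49 °C |  |  |
| remark | run made earlier | run made earlier | at 25 °C throughout | at 25 °C until 1.5 min, from then on at 55 °C |
| time |  |  | 3.0 min | 3.0 min |

east run (percent of the substrate charged)

| time / min | first product / % | substrate / % |
|---|---|---|
| 0.417 | 16.0 | 34.9 |
| 1.00 | 20.2 | 12.2 |
| 2.00 | 21.4 | 4.8 |
| 3.00 | 22.3 | 2.8 |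

south run (percent of the substrate charged)

| time / s | first product / % | substrate / % |
|---|---|---|
| 10.0 | 12.0 | 37.2 |
| 25.0 | 17.2 | 12.7 |
| 60.0 | 18.9 | 3.7 |

(scatter of a reading: 0.5 percentage points)

- which one finishes higher in amount of first product, in percent of the substrate charged ("neither" within 2 percentage points) (grey / green / neither)
- amount of first product at the end, in percent of the substrate charged, grey
- amount of first product at the end, in percent of the substrate charged, green

- the numbers in the tables scatter with a standard deviation of 0.5 percentage points
- a reading or a percentage of first product counts all its forms, free or not
- a reading of substrate is of its free form alone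

Let φ be first product found per substrate lost, the selectivity for first product. Yield is φ times conversion. The last readings give φ = 0.229 in east and 0.196 in south.

For a ceiling, we take full conversion and extend φ along a straight line. Going from south to east is one temperature step, and 25 °C lies 0.412 of a step beyond east. That gives φ = 0.243, so neither flask should pass 24.3%.

For grey's floor, we keep east's φ, since grey is colder. East had 12.2% substrate left at 1.00 min and south 12.7% at 25.0 s, so east took about 2.40 times south's time to get that far, on 1.50 times south's coupling partner. Raising that combined factor to the power 0.412 and then multiplying, as a deliberately harsh allowance, by the ratio of substrate charges allows grey a slowdown of 2.71 against east. This is less than the ratio of grey's 3.0 min to east's 1.00 min, so grey should pass east's conversion at that reading, and its floor is 20.1%.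

For green's floor, we take south's last reading, 18.9%: green's hot stage is hotter and has the same partner charge, provided its partner lasts.

The midpoints differ by 0.62 percentage points, under the margin, so we say neither.

The forecast says neither, with grey at 21.3% (19% to 23.5%) and green at 20% (16% to 23.5%): “The difference is probably within 2 points”. Both central values lie inside our brackets.

The answer is neither: grey ends at 23.9% and green at 24.1%, both under the ceiling. Conversion reaches 95.1% in grey and 98.1% in green.

    substrate + coupling partner → first product + by-product (k = 0.00296 /M/s, Ea = 51.0 kJ/mol)
    coupling partner + other mono adduct → bis adduct + by-product (k = 0.00807 /M/s, Ea = 72.0 kJ/mol)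
    first product ⇌ isomer of the product (K = 0.420, k = 0.0143 /s, Ea = 91.0 kJ/mol, ΔH = −44.0 kJ/mol)
    substrate + first product ⇌ idle adduct, settled at all times (K = 55.0 /M, ΔH = −2.00 kJ/mol)
    substrate + coupling partner → other mono adduct + by-product (k = 0.00575 /M/s, Ea = 69.0 kJ/mol)
    coupling partner + first product → bis adduct + by-product (k = 7.28 × 10⁻⁵ /M/s, Ea = 64.0 kJ/mol)
    (constants at 25 °C)

Now take φ to a further flask: green charged with 2.0 M of substrate. Its coupling partner is down to 0.00747% of its own charge, and 23.2% of its substrate stands free at 3.00 min, so east's φ gives 17.6%. That flask holds 18.3% first product.

The readings are simulated with made-up constants; scatter was added.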